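Which species stands highest after 6.0 min in cedar and in alder, and how much of it is there? Cedar has the lower activator charge.

the same everywhere: starting material 0.081 M

|  | activator | remark | time |
|---|---|---|---|
| dawn | 0.13 M | run made earlier |  |
| autumn | 0.35 M | run made earlier |  |
| cedar | 0.0890 M |  | 6.0 min |
| alder | 0.220 M |  | 6.0 min |

| run | time / min | activated form / % | starting material / % | ring / % | open dimer / % |
|---|---|---|---|---|---|
| dawn | 1.00 | 13.7 | 78.9 | 0.7 | 4.0 |
| dawn | 2.00 | 19.6 | 60.9 | 3.6 | 12.6 |
| dawn | 3.00 | 20.6 | 48.4 | 6.2 | 20.8 |
| dawn | 4.00 | 20.8 | 38.3 | 7.9 | 26.6 |
| autumn | 0.500 | 20.4 | 74.0 | 1.6 | 3.4 |
| autumn | 1.33 | 36.4 | 42.7 | 4.7 | 12.8 |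
| autumn | 2.50 | 41.2 | 19.9 | 10.2 | 22.8 |
| autumn | 4.00 | 37.7 | 7.0 | 17.7 | 28.3 |

(each reading ± 0.5 percentage points)

- in percentages every species weighs as the starting material in it: one open dimer or side product counts as two
- what was read earlier has a scatter of 0.5 percentage points, one standard deviation
- steps thought possible: starting material + activator -> activated form; activated form -> ring; starting material + activated form -> open dimer; starting material + activated form -> side product; ring <-> isomer of the product
- a reading of ring is of its free form alone

1. which of these there is most of at the end, counted by the starting material in it, cedar (open dimer / activated form / ring / starting material)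
2. which of these there is most of at the end, counted by the starting material in it, alder (open dimer / activated form / ring / starting material)
3. final amount of the leader among these, as a percentage of the starting material charged, in cedar
4. final amount of the leader among these, as a percentage of the starting material charged, in alder

Activated form has two exits. It closes to ring, or it takes up a further starting material. The second exit speeds up with [starting material], so we look for the crossing. An open dimer counts twice in percent, so open dimer gained over ring gained is twice [starting material] over the crossing level. With mean [starting material] between readings, we reckon:

dawn: 0.0302 M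
autumn: 0.0338 M
mean: 0.0320 M

This is the crossing level, the [starting material] at which activated form leaves as fast to open dimer as to ring (selectivity factor one). It is 39.5% of the charge.

The first autumn reading gives an activation constant of 1.56 L mol⁻¹ min⁻¹. The later autumn readings give the ring exit a half-life of 5.87 min. Our ladder of half-lives, with activator taken at its charge, reads, fastest first:

activation, alder: 2.02 min
open dimer exit at full charge: 2.32 min
activation, cedar: 5.00 min
ring exit: 5.87 min

Each rung is slower than the one above it.

By activation alone we reckon alder at the crossing at 2.71 min and cedar at 6.70 min, later than 6.0 min. The crossing ranks the two exits of activated form; it does not rank starting material against open dimer. For the leader we reckon apart. Over 6.0 min, these activation half-lives leave 43.6% of starting material in cedar and 12.8% in alder. Cedar's figure is above the 26.6% of open dimer read last in dawn, and alder's is below the 28.3% read last in autumn. So we expect starting material to lead in cedar and open dimer in alder.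

The forecast gives starting material at 37% (33% to 41%) in cedar and open dimer at 35% (32% to 38%) in alder: “Starting material leads in cedar and open dimer leads in alder.”

The flasks give starting material at 37.9% in cedar and open dimer at 35.6% in alder.

    starting material + activator → activated form (k = 1.60 L mol⁻¹ min⁻¹)
    activated form → ring (k = 0.140 min⁻¹)
    starting material + activated form → open dimer (k = 4.40 L mol⁻¹ min⁻¹)
    starting material + activated form → side product (k = 1.00 L mol⁻¹ min⁻¹)
    ring ⇌ isomer of the product (K = 0.670, k = 0.0460 min⁻¹)

At 3.00 min, cedar held 0.0492 M of starting material, above the crossing level of 0.0320 M. Alder then held 0.0239 M, already below it. In cedar at 1.95 min, activated form went to open dimer 1.8 times as fast as to ring. Cedar came just under the crossing level at 6.00 min, with 0.0307 M.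

All runs were computed for an exercise; noise was put on by code.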